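(The runs were computed from invented constants; scatter was added.)

The alpha run, charged with 2.7 equiv of partner, held less left-handed substrate after 30.0 min than the theta run with 1.4 equiv, 28% against 42%, on the same loading of free catalyst.

| setting | theta | alpha | Monday's | Friday's |
|---|---|---|---|---|
| left-handed substrate | 0.40 M | 0.40 M | 0.40 M | 0.40 M |
| right-handed substrate | 0.40 M | 0.40 M | 0.40 M | 0.40 M |
| partner | 1.4 equiv | 2.7 equiv | 2.20 equiv | 1.10 equiv |
| free catalyst | 0.39 mol% | 0.39 mol% | 0.39 mol% | 0.39 mol% |
| remark | run made earlier | run made earlier |  |  |
| time |  |  | 30 min | 30 min |

| run | time / min | right-handed substrate / % | left-handed substrate / % | left-handed product / % |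
|---|---|---|---|---|
| theta | 2.00 | 51 | 48 | 1 |
| theta | 6.00 | 48 | 45 | 3 |
| theta | 10.0 | 51 | 43 | 11 |
| theta | 15.0 | 50 | 39 | 15 |
| theta | 25.0 | 49 | 40 | 14 |
| theta | 30.0 | 47 | 42 | 16 |
| alpha | 5.00 | 48 | 44 | 8 |
| alpha | 10.0 | 49 | 40 | 16 |
| alpha | 15.0 | 45 | 32 | 22 |
| alpha | 20.0 | 46 | 29 | 23 |
| alpha | 25.0 | 44 | 29 | 26 |
| alpha | 30.0 | 43 | 28 | 25 |

(standard deviation of a reading: 1.5 percentage points)

- which of the two ends with the higher excess of right-handed substrate over left-handed substrate among what is left of the two ("neither" if they lie within 2 percentage points) (Monday's / Friday's / neither)
- excess of right-handed substrate over left-handed substrate among what is left of the two at the end, Monday's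
- excess of right-handed substrate over left-handed substrate among what is left of the two at the end, Friday's

- free catalyst is single-handed; left-handed substrate and right-handed substrate are mirror images of each other, charged as a racemate, each of them at the stated concentration
- an excess is the difference of the two amounts in percent of their sum
- an excess is below zero if the other one leads

I went through the alpha flask slowly. In the first minutes the left-handed substrate goes while the right-handed one stays near its charge: after 5.00 min they read 44% and 48%. I took the rate as first order in c left-handed substrate and in c partner; in the alpha flask, with partner in excess, that is pseudo-first-order in the substrate. By 15.0 min the left-handed substrate of alpha read 32%, and over the next 15.0 min it went down by 4 percentage points. At the end of alpha the left-handed product read 25% of the two substrates, which accounts for 18.5% of the partner charged. So in alpha, making left-handed product did not use up the partner, and I supposed that something else ran down on a clock of its own.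

At fixed time, loading and concentration, the logarithm of charged over remaining should then grow in proportion to the partner charge. I carried this as the loss number: ln(charged/remaining) per equivalent of partner. I took the last three alpha readings as one end level; they average 28.7% left-handed and 44.3% right-handed, against 50 charged, so the left-handed loss number is 0.206 and the right-handed one 0.0446. Theta's last three readings give a lower left-handed 0.153, but its loss is smaller against the same scatter, so I leaned on alpha. That gave me 17.6% for Monday's and 8.86% for Friday's.

The forecast chose Monday's, with 17% (13% to 21%) for Monday's and 8% (5% to 11.5%) for Friday's, holding that “the extent is set by the partner”. My figures lay slightly above it.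

Monday's ended at 16.4% and Friday's at 8.18%, so Monday's ended higher. The two flasks ended with close shares: free catalyst 58.8% and 58.8% of the catalyst charged, partner 49% and 47% of its own charge. The left-handed substrate remaining, 63% of charge on Monday's and 79% on Friday's, gives loss numbers of 0.210 and 0.212, beside the 0.206 read from alpha.

    partner + free catalyst + left-handed substrate → free catalyst + left-handed product (k = 0.455 L² mol⁻² s⁻¹)
    partner + free catalyst + right-handed substrate → free catalyst + right-handed product (k = 0.0142 L² mol⁻² s⁻¹)
    left-handed substrate ⇌ right-handed substrate (k = 2.83 × 10⁻⁴ s⁻¹)
    2 free catalyst → spent catalyst (k = 0.125 L mol⁻¹ s⁻¹)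
    left-handed product ⇌ right-handed product (k = 9.93 × 10⁻⁵ s⁻¹)
    partner → decomposed reagent (k = 2.31 × 10⁻⁴ s⁻¹)

For Monday's recipe with 0.880 equiv of partner, the loss numbers give 83.4% of the left-handed and 96.2% of the right-handed substrate remaining, an excess of 7.09%. That flask gave 6.53%, with 83% of the left-handed and 95% of the right-handed substrate remaining.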